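**Plan**

- Numbering: ring A is the 4-hydroxy-3,5-dimethoxyphenyl ring carrying the C7–C8–C9 chain; ring B is the sinapyl alcohol ring, bound to C8 through its phenol oxygen O4'.
- Retrosynthesis: the two CH2OH groups (C9 and the allylic carbon on ring B) go back to ethyl esters and the ring A phenol to its acetate; then the O4'–C8 and C7–C8 bonds are cut together.
- Enabling feature: C8 bears three different partners, O4' of ring B, the carbinol carbon C7 on ring A and C9, which correspond to a phenol O–H, an aldehyde carbonyl and the carbene carbon of a diazoacetate.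
- Forward: sinapic acid is esterified, syringaldehyde is acetylated, both are joined with ethyl diazoacetate in one open-chain three-component coupling (no ring forms), and one hydride reduction gives the target.
- Stereochemistry: C7 and C8 are both created in the coupling, syn (threo) through a closed transition state on zirconium and 7R,8R through the chiral BINOL ligand; the E alkene is carried in from sinapic acid.

Key step: step 3

Assumption: the (R)-enantiomer of 3,3'-diiodo-BINOL on zirconium is taken to deliver the (2S,3R) adduct; this sense is assigned by analogy only, and the (S)-ligand would be taken if the opposite sense were found.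

Step 1
Reactants: 1 sinapic acid ((E)-3-(4-hydroxy-3,5-dimethoxyphenyl)prop-2-enoic acid)
Product: 2 ethyl sinapate (ethyl (E)-3-(4-hydroxy-3,5-dimethoxyphenyl)prop-2-enoate)
Conditions: EtOH, H2SO4 (cat.), reflux
Reagents that add atoms: ethanol, CCO
Why: Fischer esterification, an acid-catalysed equilibrium driven to the ester by ethanol as solvent, should leave the phenol and the E alkene untouched.

Step 2
Reactants: 3 syringaldehyde (4-hydroxy-3,5-dimethoxybenzaldehyde)
Product: 4 4-formyl-2,6-dimethoxyphenyl acetate
Conditions: Ac2O, pyridine, DMAP (cat.), CH2Cl2, 0 °C to rt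
Reagents that add atoms: acetic anhydride, CC(=O)OC(C)=O
Why: DMAP-catalysed O-acetylation of the phenol spares the aldehyde, and the acetate both hides the phenol from the carbenoid of step 3 and makes the carbonyl group more electrophilic.

Step 3
Reactants: 2 ethyl sinapate; 4 4-formyl-2,6-dimethoxyphenyl acetate; 5 ethyl diazoacetate
Product: 8 ethyl (2S,3R)-3-(4-acetoxy-3,5-dimethoxyphenyl)-2-{4-[(E)-3-ethoxy-3-oxoprop-1-enyl]-2,6-dimethoxyphenoxy}-3-hydroxypropanoate, via carbenoid Rh2(OAc)4(=CHCO2Et) 6 (not isolated), via oxonium ylide enol 7 (not isolated)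
Conditions: Rh2(OAc)4 (2 mol %), Zr(Ot-Bu)4 (20 mol %), (R)-3,3'-I2-BINOL (22 mol %), 4 Å MS, CH2Cl2, 0 °C; 2 and 5 (1.5 equiv) added together over 3 h to 4 (1.5 equiv) and the catalysts
Reagents that add atoms: none
Why: Proposed new method: Rh2(OAc)4 expels N2 from 5 to give the electrophilic carbenoid 6, the phenolic oxygen O4' of 2 (free or exchanged onto zirconium as an aryloxide) adds to the carbene carbon to make the O4'–C8 bond, and a shift of the proton or of zirconium from the oxonium oxygen to the ester carbonyl oxygen through a five-membered array releases rhodium and gives the enol form 7 of the ylide with the aryloxy group cis to the enol oxygen, which then attacks the Zr-bound aldehyde 4 through C8 to make the C7–C8 bond. The closest known reaction type is the three-component coupling of aryl diazoacetates, alcohols and aromatic aldehydes under Rh2(OAc)4 and a chiral co-catalyst made from a zirconium tetraalkoxide Zr(OR)4 and a BINOL, in which an oxonium ylide is intercepted by aldol addition before the 1,2-proton shift; an acceptor-only diazoacetate combined with a phenol as the O–H partner has not been shown in that manifold. No ring closes, since both bonds are formed on an open chain. C7 and C8 arise together: their syn (threo) relationship is expected from a chair-like transition state held on zirconium in which the cis-chelated enolate meets the aldehyde with its aryl group equatorial, and the absolute sense, (2S,3R) in 8, is set by the (R)-configured BINOL ligand that shields one face of the bound aldehyde. The step needs aldol capture to outrun the proton shift that ends in plain O–H insertion and needs the carbenoid to choose the phenol over the alkene and the aldehyde oxygen; in 4 the two meta-methoxy groups and the para-acetoxy group make the carbonyl electron-poor and a fast acceptor, the acrylate alkene of 2 is too electron-poor to be cyclopropanated, and slow co-addition of 2 and 5 keeps free phenol (the proton source) and free diazo compound scarce. A Lewis acid with bulky, non-competing tert-butoxide ligands is chosen over a chiral phosphoric acid because a Brønsted acid would shuttle the enol proton and favour the insertion product.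

Step 4
Reactants: 8 ethyl (2S,3R)-3-(4-acetoxy-3,5-dimethoxyphenyl)-2-{4-[(E)-3-ethoxy-3-oxoprop-1-enyl]-2,6-dimethoxyphenoxy}-3-hydroxypropanoate
Product: 9 (1R,2R)-1-(4-hydroxy-3,5-dimethoxyphenyl)-2-{4-[(E)-3-hydroxyprop-1-enyl]-2,6-dimethoxyphenoxy}propane-1,3-diol (target)
Conditions: i-Bu2AlH (10 equiv), CH2Cl2, −78 to 0 °C; aq. potassium sodium tartrate work-up, no acid
Reagents that add atoms: none
Why: Ester reduction with excess i-Bu2AlH should take both ethyl esters to primary alcohols (the conjugated one by clean 1,2-addition, as in the standard reduction of cinnamate esters to cinnamyl alcohols) and cleave the aryl acetate reductively in the same flask, while neither stereocentre is touched and the C8 descriptor changes from S to R only because CH2OH ranks below C7.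

**Compound list**

1 | sinapic acid, (E)-3-(4-hydroxy-3,5-dimethoxyphenyl)prop-2-enoic acid | COc1cc(/C=C/C(=O)O)cc(OC)c1O | starting material
2 | ethyl sinapate, ethyl (E)-3-(4-hydroxy-3,5-dimethoxyphenyl)prop-2-enoate | CCOC(=O)/C=C/c1cc(OC)c(O)c(OC)c1 | intermediate
3 | syringaldehyde, 4-hydroxy-3,5-dimethoxybenzaldehyde | COc1cc(C=O)cc(OC)c1O | starting material
4 | 4-formyl-2,6-dimethoxyphenyl acetate | COc1cc(C=O)cc(OC)c1OC(C)=O | intermediate
5 | ethyl diazoacetate | CCOC(=O)C=[N+]=[N-] | starting material
6 | carbenoid Rh2(OAc)4(=CHCO2Et) formed from 5, not isolated (acetate bridges written as terminal Rh–O bonds) | CCOC(=O)C=[Rh](OC(C)=O)(OC(C)=O)[Rh](OC(C)=O)OC(C)=O | intermediate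
7 | enol form of the oxonium ylide from 2 and 6, not isolated: ketene hemiacetal ArO–CH=C(OH)OEt with the aryloxy group cis to the enol OH (Zr-bound in the flask, written as the free enol) | CCO/C(O)=C/Oc1c(OC)cc(/C=C/C(=O)OCC)cc1OC | intermediate
8 | ethyl (2S,3R)-3-(4-acetoxy-3,5-dimethoxyphenyl)-2-{4-[(E)-3-ethoxy-3-oxoprop-1-enyl]-2,6-dimethoxyphenoxy}-3-hydroxypropanoate (syn aldol diester) | COc1cc([C@@H](O)[C@@H](C(=O)OCC)Oc2c(OC)cc(/C=C/C(=O)OCC)cc2OC)cc(OC)c1OC(C)=O | intermediate
9 | (1R,2R)-1-(4-hydroxy-3,5-dimethoxyphenyl)-2-{4-[(E)-3-hydroxyprop-1-enyl]-2,6-dimethoxyphenoxy}propane-1,3-diol (threo, 7R,8R) | COc1cc([C@@H](O)[C@@H](CO)Oc2c(OC)cc(/C=C/CO)cc2OC)cc(OC)c1O | target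

**Step count**

Total step count: 4 (steps 1 and 2 run in parallel).
Longest linear sequence: 3 steps (1 → 2 → 8 → 9 through steps 1, 3 and 4).

**Steps most likely to fail**

Step 3 (the step labelled as a new method). The proton shift may outrun aldol capture, so that plain O–H insertion takes over. Control of the syn/anti ratio and of the aldehyde face by the zirconium–BINOL co-catalyst may also be weak, and acetyl transfer from the aryl acetate under the zirconium alkoxide is possible. The fallback is an auxiliary-controlled Evans syn aldol, all of it known chemistry, setting out from 2 and coming back to the route at 9. O-Alkylation of 2 with the known reagent (S)-4-benzyl-3-(chloroacetyl)oxazolidin-2-one (K2CO3, NaI, MeCN, rt to 50 °C) should give the aryloxyacetyl imide (S)-4-benzyl-3-({4-[(E)-3-ethoxy-3-oxoprop-1-enyl]-2,6-dimethoxyphenoxy}acetyl)oxazolidin-2-one F1. Soft enolisation with Bu2BOTf and i-Pr2NEt in CH2Cl2 at −78 °C should give the dibutylboron Z-enolate F2 (not isolated). F2 is expected to add to aldehyde 4 through the usual chair transition state and, after buffered H2O2 work-up, to give the Evans syn aldol imide F3 with the (2S,3R) configuration of 8. EtOMgBr (from EtMgBr and EtOH) in EtOH/THF at 0 °C should exchange the auxiliary for an ethyl ester and ethanolyse the aryl acetate, giving the phenolic diester F4. The i-Bu2AlH conditions of step 4 should then turn F4 into 9.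

Step 4. The aluminium aldolate may undergo retro-aldol cleavage or epimerisation at C8 before the hindered α-aryloxy ester is reduced, the reduction may stall at the aldehyde level, and the benzylic C7–O bond may ionise once the phenol is unmasked. The fallback masks the aldol hydroxyl first; it sets out from 8 and comes back at 9. Silylation (TBSOTf, 2,6-lutidine, CH2Cl2, −78 °C) should give the C7 silyl ether F5, which has no free aldolate to fragment. i-Bu2AlH should then reduce both esters and remove the acetate to give the mono-silylated triol F6. Bu4NF buffered with AcOH in THF at 0 °C should release 9.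

Step 1. The esterification is equilibrium-limited, and the electron-rich cinnamic acid may isomerise (E to Z) or oligomerise under hot acid and light. The fallback builds the alkene instead of esterifying it; it sets out from 3 and comes back at 2. Wittig olefination of 3 with the stabilised ylide Ph3P=CHCO2Et in toluene at reflux tolerates the free phenol and should give the E ester 2 directly. This makes no compound outside the list (F0).

**Further compounds**

F1 | step 3 | (S)-4-benzyl-3-({4-[(E)-3-ethoxy-3-oxoprop-1-enyl]-2,6-dimethoxyphenoxy}acetyl)oxazolidin-2-one | CCOC(=O)/C=C/c1cc(OC)c(OCC(=O)N2[C@@H](Cc3ccccc3)COC2=O)c(OC)c1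
F2 | step 3 | dibutylboron Z-enolate of F1 (not isolated) | CCCCB(CCCC)O/C(N1[C@@H](Cc2ccccc2)COC1=O)=C\Oc1c(OC)cc(/C=C/C(=O)OCC)cc1OC
F3 | step 3 | (S)-3-[(2S,3R)-3-(4-acetoxy-3,5-dimethoxyphenyl)-2-{4-[(E)-3-ethoxy-3-oxoprop-1-enyl]-2,6-dimethoxyphenoxy}-3-hydroxypropanoyl]-4-benzyloxazolidin-2-one | COc1cc([C@@H](O)[C@@H](C(=O)N2[C@@H](Cc3ccccc3)COC2=O)Oc2c(OC)cc(/C=C/C(=O)OCC)cc2OC)cc(OC)c1OC(C)=O
F4 | step 3 | ethyl (2S,3R)-2-{4-[(E)-3-ethoxy-3-oxoprop-1-enyl]-2,6-dimethoxyphenoxy}-3-hydroxy-3-(4-hydroxy-3,5-dimethoxyphenyl)propanoate | COc1cc([C@@H](O)[C@@H](C(=O)OCC)Oc2c(OC)cc(/C=C/C(=O)OCC)cc2OC)cc(OC)c1O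
F5 | step 4 | ethyl (2S,3R)-3-(4-acetoxy-3,5-dimethoxyphenyl)-3-(tert-butyldimethylsilyloxy)-2-{4-[(E)-3-ethoxy-3-oxoprop-1-enyl]-2,6-dimethoxyphenoxy}propanoate | COc1cc([C@@H](O[Si](C)(C)C(C)(C)C)[C@@H](C(=O)OCC)Oc2c(OC)cc(/C=C/C(=O)OCC)cc2OC)cc(OC)c1OC(C)=O
F6 | step 4 | (2R,3R)-3-(tert-butyldimethylsilyloxy)-3-(4-hydroxy-3,5-dimethoxyphenyl)-2-{4-[(E)-3-hydroxyprop-1-enyl]-2,6-dimethoxyphenoxy}propan-1-ol | COc1cc([C@@H](O[Si](C)(C)C(C)(C)C)[C@@H](CO)Oc2c(OC)cc(/C=C/CO)cc2OC)cc(OC)c1O
F0 | step 1 | none | none
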